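The carbocycle C13–C18 holds the C12 chain and the methyls on C15, C17 and C18 on one face and the oxygens on C14–C17 on the other. This marks it as a cis-5,6-disubstituted cyclohexa-1,3-diene that has taken up four oxygens on its free face. Cutting C13–C18 unravels that diene to an acyclic (E,Z,E)-3,5-dimethylheptatriene ending in a glyceraldehyde-derived dioxolane. Heating closes the ring in one disrotatory 6π event that fixes the C13/C18 cis pair and, through the dioxolane, its absolute sense. Singlet oxygen and directed osmylation relay this to C14–C17. Glycol cleavage then frees C12 for Wittig, Takai and Stille attachment of the pyranone.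

Key step: step 5

Numbering and faces: pyranone O1/C2–C6, chain C7–C12, carbocycle C13 (bears C12), C14 (OAc), C15 (Me, OH), C16 (OAc), C17 (Me, OH), C18 (CHMe). The "lower face" carries C12 and the three ring methyls; the "upper face" carries the four oxygens.
Assumption: the rotation sense in step 5 is taken from the inside-alkoxy model for additions to allylic ethers. It is a prediction, and the two possible products are diastereomers separable at 7 or 9.

Step 1
Reactants: 1 (S)-2,2-dimethyl-1,3-dioxolane-4-carbaldehyde (L-glyceraldehyde acetonide)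
Product: 2 (R)-4-ethynyl-2,2-dimethyl-1,3-dioxolane
Conditions: dimethyl (1-diazo-2-oxopropyl)phosphonate (1.2 equiv), K2CO3 (2 equiv), MeOH, 0 °C → rt; pentane extraction, careful concentration (volatile)
Reagents that add atoms: dimethyl (1-diazo-2-oxopropyl)phosphonate, CC(=O)C(=[N+]=[N-])P(=O)(OC)OC
Why: In this Ohira–Bestmann form of the Seyferth–Gilbert homologation, methanolysis frees the diazomethylphosphonate anion, which adds to the aldehyde and collapses through the alkylidene carbene to the terminal alkyne (new carbon = C14), while the mild carbonate base leaves the α-alkoxy stereocentre untouched.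

Step 2
Reactants: 2 (R)-4-ethynyl-2,2-dimethyl-1,3-dioxolane
Product: 3 2-{(E)-2-[(R)-2,2-dimethyl-1,3-dioxolan-4-yl]ethenyl}-4,4,5,5-tetramethyl-1,3,2-dioxaborolane
Conditions: HBpin (1.1 equiv), Cp2ZrHCl (10 mol %), Et3N (10 mol %), neat, sealed vial, 60 °C
Reagents that add atoms: pinacolborane, CC1(C)OBOC1(C)C
Why: Zirconocene-catalysed syn hydroboration of a terminal alkyne places boron on the terminal carbon and so gives only the E-alkenyl boronate, leaving ketal and stereocentre unchanged.

Step 3
Reactants: 4 (E)-2-methylbut-2-enal (tiglic aldehyde)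
Product: 5 (2Z,4E)-2-iodo-4-methylhexa-2,4-diene
Conditions: EtPPh3I, n-BuLi, THF, rt; I2, THF, −78 °C; NaHMDS, −20 °C; 4, −78 → −20 °C, dark; pentane trituration
Reagents that add atoms: ethyltriphenylphosphonium iodide, CC[P+](c1ccccc1)(c1ccccc1)c1ccccc1.[I-]; iodine, II
Why: This iodo-Wittig olefination of the Stork–Zhao type uses a non-stabilised α-iodo ylide that reacts under kinetic control to place iodine cis to the alkenyl residue (Z), and the E alkene of 4 takes no part.

Step 4
Reactants: 3 (E)-alkenyl pinacol boronate; 5 (2Z,4E)-2-iodo-4-methylhexa-2,4-diene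
Product: 6 (R)-4-[(1E,3Z,5E)-3,5-dimethylhepta-1,3,5-trien-1-yl]-2,2-dimethyl-1,3-dioxolane
Conditions: Pd(dppf)Cl2·CH2Cl2 (5 mol %), K3PO4 (3 M aq, 3 equiv), THF, rt, degassed, dark
Reagents that add atoms: none
Why: Suzuki–Miyaura coupling of an alkenyl iodide with an alkenyl boronate retains the geometry at both sp2 carbons, and working at room temperature in the dark keeps the new (E,Z,E)-triene from isomerising or closing before it is purified.

Step 5
Reactants: 6 (R)-4-[(1E,3Z,5E)-3,5-dimethylhepta-1,3,5-trien-1-yl]-2,2-dimethyl-1,3-dioxolane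
Product: 7 (R)-4-[(1S,6S)-3,5,6-trimethylcyclohexa-2,4-dien-1-yl]-2,2-dimethyl-1,3-dioxolane (dioxolanyl on C13 and methyl on C18 cis, both on the lower face)
Conditions: PhMe (0.02 M, degassed), BHT (5 mol %), sealed tube, 110 °C, dark; chromatography to remove the other diastereomer
Reagents that add atoms: none
Why: In the helical s-cis,s-cis conformer about C14–C15 and C16–C17 the six π electrons of 6 reorganise in one concerted, thermally allowed disrotatory 6π electrocyclisation, which makes the C13–C18 σ bond and moves the π bonds to C14=C15 and C16=C17. The closest known reaction type is the thermal closure of (E,Z,E)-hexa-1,3,5-trienes to cis-5,6-disubstituted cyclohexa-1,3-dienes, including cases in which a stereocentre on a terminal substituent biases the sense of rotation. The only ring formed, the six-membered carbocycle C13–C18, closes by direct bonding of the two triene termini, so all six ring atoms come from the triene and no regiochemical alternative exists. The cis relation of C13 and C18 follows from orbital symmetry together with the E geometry of both terminal alkenes, because the outward dioxolanyl and methyl groups swing to the same face while the two inward hydrogens pass each other. The absolute sense at both centres is controlled by the dioxolane stereocentre C12, expected to react with its C–O bond inside (towards H14), its CH2O carbon anti to the incoming C18 and its hydrogen outside, which exposes the C13 face that leads to 7. The step needs torquoselectivity, which rests on this allylic bias and is backed by the separability of the two diastereomers, and chemoselectivity over hydrogen shifts, geometric isomerisation and aromatisation, which is secured by the absence of any inward alkyl group, by the C15 and C17 methyls that disfavour extended conformers, by a temperature below that of 1,5-H shifts in the product and by exclusion of oxygen and light.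

Step 6
Reactants: 7 cis-5,6-disubstituted cyclohexadiene
Product: 9 cis-C14/C17 ene-diol acetonide, via endoperoxide 8 (not isolated)
Conditions: O2, TPP (1 mol %), CH2Cl2, visible light, −20 °C; lamp off, N2 purge; thiourea (1.5 equiv), MeOH, rt
Reagents that add atoms: oxygen, O=O
Why: The singlet-oxygen [4+2] cycloaddition to the ring-locked s-cis diene takes place on the upper face, opposite the two cis carbon groups on C13 and C18, which sets C14 and C17, and neutral thiourea then cleaves only the O–O bond with retention at both carbons and without the base that would start a Kornblum–DeLaMare fragmentation at C14–H.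

Step 7
Reactants: 9 cis-C14/C17 ene-diol acetonide
Product: 11 all-cis C14–C17 tetraol acetonide, via osmate ester TMEDA chelate 10 (not isolated)
Conditions: OsO4 (1.05 equiv), TMEDA (1.1 equiv), CH2Cl2, −78 °C; then aq Na2SO3, THF, reflux
Reagents that add atoms: osmium tetroxide, O=[Os](=O)(=O)=O
Why: In this hydrogen-bond-directed dihydroxylation the OsO4·TMEDA complex accepts hydrogen bonds from the C14 and C17 hydroxyls and adds suprafacially to C15=C16 on their face, which is also the face free of the C13, C17 and C18 carbon groups, so C15 and C16 receive their oxygens on the upper face.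

Step 8
Reactants: 11 all-cis C14–C17 tetraol acetonide
Product: 12 C14,C16-diacetate acetonide (C15 and C17 hydroxyls free)
Conditions: Ac2O (2.5 equiv), pyridine, DMAP (5 mol %), CH2Cl2, 0 °C → rt
Reagents that add atoms: acetic anhydride, CC(=O)OC(C)=O
Why: This is a rate-controlled selective acylation in which the two secondary hydroxyls, expected to be equatorial in the favoured chair, are esterified while the two tertiary carbinols stay free under these mild conditions.

Step 9
Reactants: 12 C14,C16-diacetate acetonide
Product: 14 ring aldehyde diacetate, via side-chain diol 13 (not isolated)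
Conditions: H5IO6 (2 equiv), EtOAc, 0 °C → rt; neutral work-up, used crude at once
Reagents that add atoms: none
Why: Periodic acid first hydrolyses the terminal ketal and then effects Malaprade cleavage of the liberated glycol, the only vicinal diol present because the ring hydroxyls at C15 and C17 are 1,3-related and flanked by esters, so the controller stereocentre is excised, C12 emerges as the aldehyde and the base-free medium spares C13.

Step 10
Reactants: 14 ring aldehyde diacetate; 15 2-(triphenylphosphoranylidene)propanal
Product: 16 (E)-2-methyl enal (C10 aldehyde, C11=C12 alkene on C13)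
Conditions: 15 (1.5 equiv), PhMe, 80 °C
Reagents that add atoms: none
Why: Wittig olefination with a stabilised formyl ylide gives the E-trisubstituted enal, the ylide is too weak a base to start E1cB loss of the C14 acetate or epimerisation of the equatorial C13 substituent, and the conjugated product is far less electrophilic than 14, so a second olefination stays slow.

Step 11
Reactants: 16 (E)-2-methyl enal
Product: 17 (E,E)-dienyl iodide (C9 iodide, C9=C10 and C11=C12 both E)
Conditions: CrCl2 (8 equiv), CHI3 (3 equiv), THF/1,4-dioxane 1:6, 0 °C → rt, dark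
Reagents that add atoms: iodoform, IC(I)I
Why: In the Takai iodo-olefination the gem-dichromium species from iodoform adds only to the aldehyde in the presence of esters and free tertiary alcohols and eliminates to the E-alkenyl iodide, a preference reinforced by the α-methyl branch and the dioxane-rich medium.

Step 12
Reactants: 18 (E)-3-iodo-2-methylacrylic acid
Product: 19 (E)-1-(1H-imidazol-1-yl)-3-iodo-2-methylprop-2-en-1-one
Conditions: CDI (1.05 equiv), CH2Cl2, rt; quick cold-water wash, dry, concentrate
Reagents that add atoms: 1,1'-carbonyldiimidazole, O=C(n1ccnc1)n1ccnc1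
Why: Carbonyldiimidazole activates the acid through the mixed anhydride with loss of CO2 under neutral conditions that keep the alkenyl iodide geometry, and the wash removes the imidazole that would otherwise protonate the dianion of the next step.

Step 13
Reactants: 19 acyl imidazole; 20 methyl 2-methyl-3-oxopentanoate
Product: 23 4-hydroxy-6-[(E)-1-iodoprop-1-en-2-yl]-3,5-dimethyl-2H-pyran-2-one, via dilithium dianion 21 (not isolated), via triketo ester 22 (not isolated)
Conditions: 20 (2.2 equiv), LDA (4.5 equiv), THF, −78 → 0 °C; 19, −78 °C; 1 M HCl quench; crude, DBU, PhMe, rt → 60 °C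
Reagents that add atoms: none
Why: Double deprotonation gives bis-enolate 21, whose more reactive γ-carbon attacks the acyl imidazole carbonyl in a Claisen-type C-acylation faster than any addition–elimination at the iodine-bearing carbon at −78 °C, the surplus dianion takes up the acidic proton of 22, and DBU-induced enol lactonisation with loss of methanol gives the planar hydroxypyranone in which the two labile stereocentres of 22 disappear.

Step 14
Reactants: 23 4-hydroxy-2-pyranone alkenyl iodide
Product: 24 2-[(E)-1-iodoprop-1-en-2-yl]-6-methoxy-3,5-dimethyl-4H-pyran-4-one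
Conditions: MeOTf (2 equiv), CH2Cl2, rt; then aq NaHCO3
Reagents that add atoms: methyl trifluoromethanesulfonate, COS(=O)(=O)C(F)(F)F
Why: Without base the hard methylating agent attacks the most basic oxygen, the lactone carbonyl, and the resulting hydroxypyrylium salt loses its proton on work-up to give the 2-methoxy-4-pyranone rather than the 4-methoxy-2-pyranone favoured by alkylation of the anion.

Step 15
Reactants: 24 2-methoxy-4-pyranone alkenyl iodide
Product: 25 2-methoxy-3,5-dimethyl-6-[(E)-1-(trimethylstannyl)prop-1-en-2-yl]-4H-pyran-4-one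
Conditions: (Me3Sn)2 (1.5 equiv), Pd(PPh3)4 (5 mol %), 1,4-dioxane, 80 °C, dark
Reagents that add atoms: hexamethylditin, C[Sn](C)(C)[Sn](C)(C)C
Why: Palladium-catalysed stannylation runs by oxidative addition to the alkenyl iodide, transmetallation with the distannane and reductive elimination with retention of the E geometry, and the excess of distannane suppresses homocoupling.

Step 16
Reactants: 17 (E,E)-dienyl iodide; 25 pyranone alkenyl stannane
Product: 26 Amaurone B, (13R,14S,15S,16R,17R,18S), 7E,9E,11E
Conditions: Pd2(dba)3·CHCl3 (5 mol %), AsPh3 (40 mol %), NMP, rt → 40 °C, degassed, dark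
Reagents that add atoms: none
Why: Stille coupling of an alkenyl stannane with an alkenyl iodide forms C8–C9 with retention at both partners under neutral conditions that leave the acetates and free tertiary alcohols alone, and the all-E triene has no cis alkene that could trigger a further electrocyclisation.

Compound list
1 | (S)-2,2-dimethyl-1,3-dioxolane-4-carbaldehyde | CC1(C)OC[C@H](O1)C=O | starting material
2 | (R)-4-ethynyl-2,2-dimethyl-1,3-dioxolane | CC1(C)OC[C@H](O1)C#C | intermediate
3 | (R,E)-alkenyl pinacol boronate carrying the dioxolane | CC1(C)OC[C@H](O1)/C=C/B2OC(C)(C)C(C)(C)O2 | intermediate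
4 | (E)-2-methylbut-2-enal | C/C=C(\C)C=O | starting material
5 | (2Z,4E)-2-iodo-4-methylhexa-2,4-diene | C/C=C(C)/C=C(\I)C | intermediate
6 | (R)-4-[(1E,3Z,5E)-3,5-dimethylhepta-1,3,5-trien-1-yl]-2,2-dimethyl-1,3-dioxolane | CC1(C)OC[C@H](O1)/C=C/C(C)=C\C(C)=C\C | intermediate
7 | (R)-4-[(1S,6S)-3,5,6-trimethylcyclohexa-2,4-dien-1-yl]-2,2-dimethyl-1,3-dioxolane | CC1(C)OC[C@H](O1)[C@@H]2[C@H](C)C(C)=CC(C)=C2 | intermediate
8 | 2,3-dioxabicyclo[2.2.2]oct-5-ene endoperoxide, C14–O–O–C17 bridge on the upper face | CC1(C)OC[C@H](O1)[C@@H]2[C@H](C)[C@@](C)(OO3)C=C(C)[C@H]23 | intermediate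
9 | cis-ene-1,4-diol, C14-OH and C17-OH on the upper face, C15=C16 | CC1(C)OC[C@H](O1)[C@@H]2[C@H](C)[C@@](C)(O)C=C(C)[C@H]2O | intermediate
10 | C15,C16 osmate(VI) ester, TMEDA chelate | CC1(C)OC[C@H](O1)[C@@H]2[C@H](C)[C@@](C)(O)[C@@H](O3)[C@@](C)(O[Os-2]34(=O)(=O)[N+](C)(C)CC[N+]4(C)C)[C@H]2O | intermediate
11 | all-cis C14–C17 tetraol acetonide | CC1(C)OC[C@H](O1)[C@@H]2[C@H](C)[C@@](C)(O)[C@@H](O)[C@@](C)(O)[C@H]2O | intermediate
12 | C14,C16-diacetate acetonide | CC1(C)OC[C@H](O1)[C@@H]2[C@H](C)[C@@](C)(O)[C@@H](OC(C)=O)[C@@](C)(O)[C@H]2OC(C)=O | intermediate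
13 | C14,C16-diacetate with free (R)-1,2-dihydroxyethyl group on C13 | OC[C@H](O)[C@@H]1[C@H](C)[C@@](C)(O)[C@@H](OC(C)=O)[C@@](C)(O)[C@H]1OC(C)=O | intermediate
14 | ring aldehyde (C12 = CHO) with all six stereocentres, diacetate | O=C[C@@H]1[C@H](C)[C@@](C)(O)[C@@H](OC(C)=O)[C@@](C)(O)[C@H]1OC(C)=O | intermediate
15 | 2-(triphenylphosphoranylidene)propanal | CC(C=O)=P(c1ccccc1)(c1ccccc1)c1ccccc1 | starting material
16 | (E)-2-methyl enal | O=C/C(C)=C/[C@@H]1[C@H](C)[C@@](C)(O)[C@@H](OC(C)=O)[C@@](C)(O)[C@H]1OC(C)=O | intermediate
17 | (E,E)-dienyl iodide | I/C=C/C(C)=C/[C@@H]1[C@H](C)[C@@](C)(O)[C@@H](OC(C)=O)[C@@](C)(O)[C@H]1OC(C)=O | intermediate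
18 | (E)-3-iodo-2-methylacrylic acid | OC(=O)/C(C)=C/I | starting material
19 | (E)-1-(1H-imidazol-1-yl)-3-iodo-2-methylprop-2-en-1-one | O=C(n1ccnc1)/C(C)=C/I | intermediate
20 | methyl 2-methyl-3-oxopentanoate | CCC(=O)C(C)C(=O)OC | starting material
21 | dilithium bis-enolate of 20 | [Li+].[Li+].CC=C([O-])C(C)=C([O-])OC | intermediate
22 | methyl (E)-7-iodo-2,4,6-trimethyl-3,5-dioxohept-6-enoate (C2/C4 epimers and tautomers) | COC(=O)C(C)C(=O)C(C)C(=O)/C(C)=C/I | intermediate
23 | 4-hydroxy-6-[(E)-1-iodoprop-1-en-2-yl]-3,5-dimethyl-2H-pyran-2-one | CC1=C(O)C(C)=C(/C(C)=C/I)OC1=O | intermediate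
24 | 2-[(E)-1-iodoprop-1-en-2-yl]-6-methoxy-3,5-dimethyl-4H-pyran-4-one | COc1oc(/C(C)=C/I)c(C)c(=O)c1C | intermediate
25 | 2-methoxy-3,5-dimethyl-6-[(E)-1-(trimethylstannyl)prop-1-en-2-yl]-4H-pyran-4-one | COc1oc(/C(C)=C/[Sn](C)(C)C)c(C)c(=O)c1C | intermediate
26 | Amaurone B | COc1oc(/C(C)=C/C=C/C(C)=C/[C@@H]2[C@H](C)[C@@](C)(O)[C@@H](OC(C)=O)[C@@](C)(O)[C@H]2OC(C)=O)c(C)c(=O)c1C | target

Total step count: 16.
Longest linear sequence: 11 steps (1 → 2 → 3 → 6 → 7 → 9 → 11 → 12 → 14 → 16 → 17 → 26).

Steps most likely to fail

Step 5. The risk is weak or inverted torquoselection, that is, the dioxolane steering C18 onto the wrong face of C13.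
- A weak bias is handled by separating the diastereomers at 7 or 9.
- An inverted bias calls for the mirror-image controller. This fallback sets out from iodide 5 and comes back at aldehyde 14.
- Bought (R)-2,2-dimethyl-1,3-dioxolane-4-carbaldehyde F1 is homologated to (S)-4-ethynyl-2,2-dimethyl-1,3-dioxolane F2.
- Hydroboration gives the (S,E)-alkenyl boronate F3, and coupling with 5 gives the (S)-dioxolanyl triene F4.
- Thermal closure should then favour the C12-epimeric diene F5, which has the ring configuration of 7.
- The chemistry of steps 6–9 carries it through the C12-epimeric endoperoxide F6, the C12-epimeric ene-diol F7, the C12-epimeric osmate chelate F8, the C12-epimeric tetraol F9, the C12-epimeric diacetate acetonide F10 and the C12-epimeric side-chain diol F11.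
- Glycol cleavage of F11 erases C12 as a stereocentre and delivers 14.

Step 10. The risk is β-elimination of the C14 acetate, or stalling of the olefination at the hindered aldehyde, at the temperature the sluggish formyl ylide needs. The fallback sets out from aldehyde 14 and comes back at enal 16.
- 14 is olefinated at room temperature in CH2Cl2 with the more nucleophilic ethyl 2-(triphenylphosphoranylidene)propanoate to give the (E)-2-methyl enoate diacetate F12.
- Excess DIBAL-H reduces the ester and removes both acetates to give the allylic alcohol pentaol F13.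
- MnO2 oxidises only the allylic primary alcohol to the enal tetraol F14.
- The selective acetylation of step 8 then returns 16.

Step 7. The risk is slow osmylation or insufficient facial control at the hindered trisubstituted alkene if hydrogen-bond direction is not decisive. The fallback replaces hydroxyl direction by steric control on the rigid bicycle. It sets out from endoperoxide 8, isolated after the photooxygenation, and comes back at tetraol 11.
- In 8 the dioxolanyl and C18 methyl groups on the two-carbon bridge lean over the alkene face remote from the peroxide.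
- Catalytic OsO4/NMO in acetone–water should therefore approach beside the O–O bridge and give the peroxy diol F15.
- Reduction of the O–O bond of F15 with thiourea gives 11.

Further compounds
F1 | step 5 | (R)-2,2-dimethyl-1,3-dioxolane-4-carbaldehyde | CC1(C)OC[C@@H](O1)C=O
F2 | step 5 | (S)-4-ethynyl-2,2-dimethyl-1,3-dioxolane | CC1(C)OC[C@@H](O1)C#C
F3 | step 5 | (S,E)-alkenyl pinacol boronate | CC1(C)OC[C@@H](O1)/C=C/B2OC(C)(C)C(C)(C)O2
F4 | step 5 | (S)-4-[(1E,3Z,5E)-3,5-dimethylhepta-1,3,5-trien-1-yl]-2,2-dimethyl-1,3-dioxolane | CC1(C)OC[C@@H](O1)/C=C/C(C)=C\C(C)=C\C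
F5 | step 5 | C12-epimeric diene | CC1(C)OC[C@@H](O1)[C@@H]2[C@H](C)C(C)=CC(C)=C2
F6 | step 5 | C12-epimeric endoperoxide | CC1(C)OC[C@@H](O1)[C@@H]2[C@H](C)[C@@](C)(OO3)C=C(C)[C@H]23
F7 | step 5 | C12-epimeric ene-diol | CC1(C)OC[C@@H](O1)[C@@H]2[C@H](C)[C@@](C)(O)C=C(C)[C@H]2O
F8 | step 5 | C12-epimeric osmate chelate | CC1(C)OC[C@@H](O1)[C@@H]2[C@H](C)[C@@](C)(O)[C@@H](O3)[C@@](C)(O[Os-2]34(=O)(=O)[N+](C)(C)CC[N+]4(C)C)[C@H]2O
F9 | step 5 | C12-epimeric tetraol | CC1(C)OC[C@@H](O1)[C@@H]2[C@H](C)[C@@](C)(O)[C@@H](O)[C@@](C)(O)[C@H]2O
F10 | step 5 | C12-epimeric diacetate acetonide | CC1(C)OC[C@@H](O1)[C@@H]2[C@H](C)[C@@](C)(O)[C@@H](OC(C)=O)[C@@](C)(O)[C@H]2OC(C)=O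
F11 | step 5 | C12-epimeric side-chain diol | OC[C@@H](O)[C@@H]1[C@H](C)[C@@](C)(O)[C@@H](OC(C)=O)[C@@](C)(O)[C@H]1OC(C)=O
F12 | step 10 | (E)-2-methyl enoate diacetate | CCOC(=O)/C(C)=C/[C@@H]1[C@H](C)[C@@](C)(O)[C@@H](OC(C)=O)[C@@](C)(O)[C@H]1OC(C)=O
F13 | step 10 | allylic alcohol pentaol | OC/C(C)=C/[C@@H]1[C@H](C)[C@@](C)(O)[C@@H](O)[C@@](C)(O)[C@H]1O
F14 | step 10 | enal tetraol | O=C/C(C)=C/[C@@H]1[C@H](C)[C@@](C)(O)[C@@H](O)[C@@](C)(O)[C@H]1O
F15 | step 7 | peroxy diol | CC1(C)OC[C@H](O1)[C@@H]2[C@H](C)[C@@](C)(OO3)[C@@H](O)[C@@](C)(O)[C@H]23
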